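**Plan**

1. Retrosynthetic cuts, in order: the fifteen O-benzyl groups and the terminal 3-O-galloyl ester; then ring C of the upper flavan across C3–C4 and O1–C2 (retro hetero-Diels–Alder), which also opens the 16-membered macrolide; then the lower 3-O ester, the lower C8–upper C4 bond and the ring B–gallate diaryl ether.
2. Feature used: in the upper unit, O1–C8a–C4a–C4 of ring A is a latent o-quinone methide whose methide carbon C4 sits on C8 of the lower flavan, and the C2 aryl (ring B) is tied through its 2′-O-gallate bridge to O3 of that same lower flavan, so heterodiene and C2=C3 dienophile lie in one chain.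
3. Forward: (−)-epigallocatechin gives the lower unit carrying ring A as a C8 benzhydryl ether; a diaryl ether fragment gives ring B with a (Z)-alkenylboronate and the bridging acid; esterification joins them; the cycloaddition closes ring C and the macrocycle; C–B becomes C–OH, then gallate and hydrogenolysis.
4. Stereochemistry: lower C2/C3 from the chiral pool; upper C2/C3 cis from the Z alkene; C3/C4 trans and the absolute sense from an exo cycloaddition steered by the lower unit through the bridge; C–B oxidation with retention.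

Key step: step 16

Remark: 1, 4, 12, 14 and 25 are taken as purchasable; the benzhydryl carbon made in step 6 is carried as an epimer mixture (9–11, 20, 21) because it becomes trigonal in 22.

**Route**

Step 1
Reactants: 1 2,4,6-trihydroxybenzaldehyde
Product: 2 2,4-bis(benzyloxy)-6-hydroxybenzaldehyde
Conditions: BnBr (2.05 equiv), K2CO3, DMF, 0 °C → rt
Reagents that add atoms: benzyl bromide, BrCc1ccccc1
Why: Williamson etherification in which the 4-OH and one ortho OH react while the last ortho OH, hydrogen-bonded to the formyl oxygen, stays free.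

Step 2
Reactants: 2 2,4-bis(benzyloxy)-6-hydroxybenzaldehyde
Product: 3 2-(allyloxy)-4,6-bis(benzyloxy)benzaldehyde
Conditions: allyl bromide, K2CO3, DMF, 60 °C
Reagents that add atoms: allyl bromide, C=CCBr
Why: Williamson allylation of the chelated phenol; allyl neither migrates to an alkoxide nor reacts with an aryllithium and later leaves under neutral zerovalent palladium catalysis.

Step 3
Reactants: 4 (−)-epigallocatechin
Product: 5 (2R,3R)-5,7-bis(benzyloxy)-2-[3,4,5-tris(benzyloxy)phenyl]chroman-3-ol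
Conditions: BnBr (5.5 equiv), K2CO3, DMF, −10 °C → rt, N2
Reagents that add atoms: benzyl bromide, BrCc1ccccc1
Why: chemoselective Williamson benzylation of the five phenols over the secondary alcohol, run cold and oxygen-free to avoid pyrogallol oxidation and C2 epimerisation; C2 and C3 come unchanged from 4.

Step 4
Reactants: 5 penta-O-benzyl-epigallocatechin
Product: 6 8-bromo derivative of 5
Conditions: NBS, CH2Cl2, −78 °C → rt
Reagents that add atoms: N-bromosuccinimide, O=C1CCC(=O)N1Br
Why: electrophilic aromatic bromination at C8, the most nucleophilic position of the 5,7-dialkoxychroman ring, as is known for benzylated epicatechin.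

Step 5
Reactants: 6 8-bromo-penta-O-benzyl-epigallocatechin
Product: 7 3-O-tert-butyldimethylsilyl ether of 6
Conditions: TBSCl, imidazole, DMF, rt
Reagents that add atoms: tert-butyldimethylsilyl chloride, CC(C)(C)[Si](C)(C)Cl
Why: silyl protection of the 3-OH so that it cannot quench the aryllithium of the next step.

Step 6
Reactants: 7 silyl ether of the 8-bromide; 3 2-(allyloxy)-4,6-bis(benzyloxy)benzaldehyde
Product: 10 lower flavan silyl ether with C8–CH(OMe)[2-(allyloxy)-4,6-bis(benzyloxy)phenyl] (epimer mixture at the benzhydryl carbon), via C8-aryllithium 8 (not isolated), via benzhydrol 9 (not isolated)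
Conditions: t-BuLi (2.1 equiv), THF, −78 °C; 3, −78 → 0 °C; H2O; crude carbinol: MeOH, PPTS (cat.), CH2Cl2, rt
Reagents that add atoms: methanol, CO
Why: bromine–lithium exchange and 1,2-addition of the aryllithium to the aldehyde make the lower C8–upper C4 bond, and SN1 methanolysis of the benzhydrol (cation stabilised by two 2,4,6-trioxygenated rings) stores the future methide carbon as a base-stable methyl ether.

Step 7
Reactants: 10 benzhydryl methyl ether silyl ether
Product: 11 the corresponding free 3-alcohol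
Conditions: TBAF, THF, rt
Reagents that add atoms: none
Why: fluoride-induced desilylation frees the 3-OH for the ester union while all ethers persist.

Step 8
Reactants: 12 methyl gallate
Product: 13 methyl 3,4-bis(benzyloxy)-5-hydroxybenzoate
Conditions: BnBr (2.0 equiv), K2CO3, DMF, rt
Reagents that add atoms: benzyl bromide, BrCc1ccccc1
Why: Williamson benzylation follows phenol acidity (4-OH first, then one 3-OH) and leaves one meta OH as the later diaryl ether oxygen.

Step 9
Reactants: 14 3,4,5-tris(benzyloxy)benzaldehyde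
Product: 15 2-bromo-3,4,5-tris(benzyloxy)benzaldehyde
Conditions: NBS, MeCN, rt, dark
Reagents that add atoms: N-bromosuccinimide, O=C1CCC(=O)N1Br
Why: electrophilic aromatic bromination at the only kind of free ring position, ortho to the formyl group, as is known for the trimethoxy analogue.

Step 10
Reactants: 13 methyl 3,4-bis(benzyloxy)-5-hydroxybenzoate; 15 2-bromo-3,4,5-tris(benzyloxy)benzaldehyde
Product: 16 methyl 3,4-bis(benzyloxy)-5-[2,3,4-tris(benzyloxy)-6-formylphenoxy]benzoate
Conditions: CuI (10 mol%), picolinic acid (20 mol%), K3PO4, DMSO, 90 °C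
Reagents that add atoms: none
Why: Ullmann diaryl ether synthesis in which the ortho formyl group activates the hindered bromide toward monovalent copper and the picolinate ligand tolerates the flanking benzyloxy groups.

Step 11
Reactants: 16 diaryl ether aldehyde
Product: 17 methyl 3,4-bis(benzyloxy)-5-[2,3,4-tris(benzyloxy)-6-ethynylphenoxy]benzoate
Conditions: dimethyl (1-diazo-2-oxopropyl)phosphonate, K2CO3, MeOH/THF, 0 °C → rt
Reagents that add atoms: dimethyl (1-diazo-2-oxopropyl)phosphonate, CC(=O)C(=[N+]=[N-])P(=O)(OC)OC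
Why: Ohira–Bestmann (Seyferth–Gilbert) homologation of the aryl aldehyde to the terminal alkyne under conditions that leave the methyl ester unchanged.

Step 12
Reactants: 17 aryl alkyne
Product: 18 methyl 3,4-bis(benzyloxy)-5-{2,3,4-tris(benzyloxy)-6-[(Z)-2-(4,4,5,5-tetramethyl-1,3,2-dioxaborolan-2-yl)ethenyl]phenoxy}benzoate
Conditions: HBpin, [Rh(cod)Cl]2 (cat.), P(i-Pr)3, Et3N, cyclohexane/THF, rt
Reagents that add atoms: pinacolborane, CC1(C)OBOC1(C)C
Why: rhodium-catalysed trans-hydroboration of a terminal alkyne through a rhodium vinylidene gives the anti-Markovnikov (Z)-alkenylboronate, which fixes the later C2/C3 cis relationship.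

Step 13
Reactants: 18 (Z)-alkenylboronate methyl ester
Product: 19 the corresponding benzoic acid
Conditions: LiOH·H2O, THF/H2O, rt → 40 °C; then cold 1 M HCl to pH 4
Reagents that add atoms: lithium hydroxide, [Li+].[OH-]
Why: saponification of the methyl benzoate; the pinacol boronate should only form a reversible hydroxy ate complex and return on acidification.

Step 14
Reactants: 11 lower-unit alcohol; 19 bridging acid
Product: 20 3-O-ester of 11 with 19
Conditions: DCC, DMAP, CH2Cl2, rt
Reagents that add atoms: none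
Why: Steglich esterification, the standard acylation of the axial 3-OH of benzylated epi-flavan-3-ols, with retention at C3.

Step 15
Reactants: 20 allyl-protected ester
Product: 21 the free ring A phenol
Conditions: Pd(PPh3)4 (5 mol%), morpholine, THF, 0 °C → rt
Reagents that add atoms: none
Why: Tsuji–Trost-type deallylation under neutral conditions, with morpholine as allyl acceptor, frees the phenol that becomes O1 without touching boronate, ester or benzyl ethers.

Step 16
Reactants: 21 phenolic benzhydryl methyl ether with tethered (Z)-alkenylboronate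
Product: 23 dodeca-O-benzyl macrocycle with Bpin on the upper C3 (CIP 2S,3R,4R; spatially as in 27), via o-quinone methide 22 (not isolated)
Conditions: toluene (about 1 mM), 4 Å MS, 100 °C
Reagents that add atoms: none
Why: Proposed new method: on heating, the phenol O–H of 21 passes its proton to the benzhydryl OMe and methanol leaves, giving the ring A o-quinone methide 22 (O1=C8a–C4a=C4, with C8 of the lower flavan already on C4), and this electron-poor 1-oxadiene adds suprafacially across the tethered (Z)-alkenylboronate in an inverse-electron-demand hetero-Diels–Alder reaction in which C3–C4 forms ahead of O1–C2. The closest known reaction types are the [4+2] cycloaddition of o-quinone methides with styrenes to 2-arylchromans, including intramolecular cases, and the macrocyclising Diels–Alder reaction; a β-borylstyrene as 2π partner and the ring size are the untested parts. Two rings close in the one event: ring C as a six-membered ring by [4+2] cycloaddition, and the 16-membered macrolide through the C3–C4 bond as an endo closure (both alkene carbons end inside the ring). Regiochemistry rests on the styrene-type polarisation of the alkene, which boron reinforces because it is no π-donor, so that the boron-bearing carbon bonds to the methide carbon and the benzylic carbon to O1, whereas an acyloxy or alkoxy group on C3 would polarise the alkene the opposite way, which is why O3 is carried as boron. C2 and C3 become cis because the Z geometry is transferred stereospecifically, C3 and C4 become trans through the exo transition state on the E-quinone methide, and the absolute sense at C4 should come from the lower unit, whose axial (3R)-ester oxygen points to the open exo side only on the face that gives 4R, where the short bridge can reach ring B, while the other face would need an endo mode that stacks ring B, the boronate and the bridging gallate over ring A against its C5 benzyloxy group. The selectivities needed are cycloaddition over boron-to-carbon alkenyl transfer and over intermolecular capture of the quinone methide, for which the weakly Lewis-acidic pinacol ester, the absence of diol, base or acid, and high dilution are chosen.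

Step 17
Reactants: 23 macrocyclic boronate
Product: 24 dodeca-O-benzyl macrocyclic flavan-3-ol (upper unit 2R,3R,4R)
Conditions: NaBO3·4H2O, THF/H2O, rt
Reagents that add atoms: sodium perborate, [Na+].[O-]OB=O
Why: oxidation of the secondary C–B bond by 1,2-migration from boron to oxygen occurs with retention, so the 3-OH is cis to ring B and trans to the C4 aryl, and the mild perborate spares the ester.

Step 18
Reactants: 24 macrocyclic alcohol; 25 3,4,5-tris(benzyloxy)benzoic acid
Product: 26 pentadeca-O-benzyl derivative of the target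
Conditions: DCC, DMAP, CH2Cl2, rt → 40 °C
Reagents that add atoms: none
Why: Steglich esterification of the hindered axial 3-OH, as in the 3-O-galloylation of upper units of benzylated procyanidins.

Step 19
Reactants: 26 pentadeca-O-benzyl derivative
Product: 27 CNP0601265.1
Conditions: H2 (1 atm), Pd(OH)2/C, THF/MeOH/H2O, rt
Reagents that add atoms: none
Why: hydrogenolysis of all fifteen benzyl ethers, a reaction that leaves aryl esters, the diaryl ether and the C4–C8 bond intact in benzylated flavan-3-ol gallate oligomers.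

**Compound list**

1 | 2,4,6-trihydroxybenzaldehyde | O=Cc1c(O)cc(O)cc1O | starting material
2 | 2,4-bis(benzyloxy)-6-hydroxybenzaldehyde | O=Cc1c(O)cc(OCc2ccccc2)cc1OCc1ccccc1 | intermediate
3 | 2-(allyloxy)-4,6-bis(benzyloxy)benzaldehyde | C=CCOc1cc(OCc2ccccc2)cc(OCc2ccccc2)c1C=O | intermediate
4 | (−)-epigallocatechin, (2R,3R) | O[C@@H]1Cc2c(O)cc(O)cc2O[C@@H]1c1cc(O)c(O)c(O)c1 | starting material
5 | (2R,3R)-5,7-bis(benzyloxy)-2-[3,4,5-tris(benzyloxy)phenyl]chroman-3-ol | O[C@@H]1Cc2c(OCc3ccccc3)cc(OCc3ccccc3)cc2O[C@@H]1c1cc(OCc2ccccc2)c(OCc2ccccc2)c(OCc2ccccc2)c1 | intermediate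
6 | 8-bromo derivative of 5 | O[C@@H]1Cc2c(OCc3ccccc3)cc(OCc3ccccc3)c(Br)c2O[C@@H]1c1cc(OCc2ccccc2)c(OCc2ccccc2)c(OCc2ccccc2)c1 | intermediate
7 | 3-O-TBS ether of 6 | CC(C)(C)[Si](C)(C)O[C@@H]1Cc2c(OCc3ccccc3)cc(OCc3ccccc3)c(Br)c2O[C@@H]1c1cc(OCc2ccccc2)c(OCc2ccccc2)c(OCc2ccccc2)c1 | intermediate
8 | C8-aryllithium from 7 | CC(C)(C)[Si](C)(C)O[C@@H]1Cc2c(OCc3ccccc3)cc(OCc3ccccc3)c([Li])c2O[C@@H]1c1cc(OCc2ccccc2)c(OCc2ccccc2)c(OCc2ccccc2)c1 | intermediate
9 | benzhydrol: 7 with Br replaced by CH(OH)[2-(allyloxy)-4,6-bis(benzyloxy)phenyl], epimer mixture | CC(C)(C)[Si](C)(C)O[C@@H]1Cc2c(OCc3ccccc3)cc(OCc3ccccc3)c(C(O)c3c(OCC=C)cc(OCc4ccccc4)cc3OCc3ccccc3)c2O[C@@H]1c1cc(OCc2ccccc2)c(OCc2ccccc2)c(OCc2ccccc2)c1 | intermediate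
10 | methyl ether of 9, epimer mixture | CC(C)(C)[Si](C)(C)O[C@@H]1Cc2c(OCc3ccccc3)cc(OCc3ccccc3)c(C(OC)c3c(OCC=C)cc(OCc4ccccc4)cc3OCc3ccccc3)c2O[C@@H]1c1cc(OCc2ccccc2)c(OCc2ccccc2)c(OCc2ccccc2)c1 | intermediate
11 | desilylated 10 (free 3-OH), epimer mixture | O[C@@H]1Cc2c(OCc3ccccc3)cc(OCc3ccccc3)c(C(OC)c3c(OCC=C)cc(OCc4ccccc4)cc3OCc3ccccc3)c2O[C@@H]1c1cc(OCc2ccccc2)c(OCc2ccccc2)c(OCc2ccccc2)c1 | intermediate
12 | methyl gallate | COC(=O)c1cc(O)c(O)c(O)c1 | starting material
13 | methyl 3,4-bis(benzyloxy)-5-hydroxybenzoate | COC(=O)c1cc(O)c(OCc2ccccc2)c(OCc2ccccc2)c1 | intermediate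
14 | 3,4,5-tris(benzyloxy)benzaldehyde | O=Cc1cc(OCc2ccccc2)c(OCc2ccccc2)c(OCc2ccccc2)c1 | starting material
15 | 2-bromo-3,4,5-tris(benzyloxy)benzaldehyde | O=Cc1cc(OCc2ccccc2)c(OCc2ccccc2)c(OCc2ccccc2)c1Br | intermediate
16 | methyl 3,4-bis(benzyloxy)-5-[2,3,4-tris(benzyloxy)-6-formylphenoxy]benzoate | COC(=O)c1cc(Oc2c(C=O)cc(OCc3ccccc3)c(OCc3ccccc3)c2OCc2ccccc2)c(OCc2ccccc2)c(OCc2ccccc2)c1 | intermediate
17 | methyl 3,4-bis(benzyloxy)-5-[2,3,4-tris(benzyloxy)-6-ethynylphenoxy]benzoate | COC(=O)c1cc(Oc2c(C#C)cc(OCc3ccccc3)c(OCc3ccccc3)c2OCc2ccccc2)c(OCc2ccccc2)c(OCc2ccccc2)c1 | intermediate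
18 | (Z)-alkenyl pinacolboronate methyl ester | COC(=O)c1cc(Oc2c(/C=C\B3OC(C)(C)C(C)(C)O3)cc(OCc3ccccc3)c(OCc3ccccc3)c2OCc2ccccc2)c(OCc2ccccc2)c(OCc2ccccc2)c1 | intermediate
19 | (Z)-alkenyl pinacolboronate acid | OC(=O)c1cc(Oc2c(/C=C\B3OC(C)(C)C(C)(C)O3)cc(OCc3ccccc3)c(OCc3ccccc3)c2OCc2ccccc2)c(OCc2ccccc2)c(OCc2ccccc2)c1 | intermediate
20 | 3-O-ester of 11 with 19 (allyl ether, benzhydryl methyl ether, Z-alkenylboronate) | O=C(O[C@@H]1Cc2c(OCc3ccccc3)cc(OCc3ccccc3)c(C(OC)c3c(OCC=C)cc(OCc4ccccc4)cc3OCc3ccccc3)c2O[C@@H]1c1cc(OCc2ccccc2)c(OCc2ccccc2)c(OCc2ccccc2)c1)c1cc(Oc2c(/C=C\B3OC(C)(C)C(C)(C)O3)cc(OCc3ccccc3)c(OCc3ccccc3)c2OCc2ccccc2)c(OCc2ccccc2)c(OCc2ccccc2)c1 | intermediate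
21 | deallylated 20 (free ring A phenol) | O=C(O[C@@H]1Cc2c(OCc3ccccc3)cc(OCc3ccccc3)c(C(OC)c3c(O)cc(OCc4ccccc4)cc3OCc3ccccc3)c2O[C@@H]1c1cc(OCc2ccccc2)c(OCc2ccccc2)c(OCc2ccccc2)c1)c1cc(Oc2c(/C=C\B3OC(C)(C)C(C)(C)O3)cc(OCc3ccccc3)c(OCc3ccccc3)c2OCc2ccccc2)c(OCc2ccccc2)c(OCc2ccccc2)c1 | intermediate
22 | (E)-o-quinone methide: 3,5-bis(benzyloxy)-6-(arylmethylidene)cyclohexa-2,4-dienone on lower C8, with tethered Z-alkenylboronate | O=C(O[C@@H]1Cc2c(OCc3ccccc3)cc(OCc3ccccc3)c(/C=C3/C(=O)C=C(OCc4ccccc4)C=C3OCc3ccccc3)c2O[C@@H]1c1cc(OCc2ccccc2)c(OCc2ccccc2)c(OCc2ccccc2)c1)c1cc(Oc2c(/C=C\B3OC(C)(C)C(C)(C)O3)cc(OCc3ccccc3)c(OCc3ccccc3)c2OCc2ccccc2)c(OCc2ccccc2)c(OCc2ccccc2)c1 | intermediate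
23 | dodeca-O-benzyl macrocycle with Bpin on upper C3 (ring B and boron cis; boron and lower flavan trans) | CC1(C)OB(OC1(C)C)[C@@H]1[C@@H]2c3c(OCc4ccccc4)cc(OCc4ccccc4)cc3O[C@@H]1c1cc(OCc4ccccc4)c(OCc4ccccc4)c(OCc4ccccc4)c1Oc1cc(cc(OCc4ccccc4)c1OCc4ccccc4)C(=O)O[C@@H]1Cc3c(OCc4ccccc4)cc(OCc4ccccc4)c2c3O[C@@H]1c1cc(OCc4ccccc4)c(OCc4ccccc4)c(OCc4ccccc4)c1 | intermediate
24 | dodeca-O-benzyl macrocyclic flavan-3-ol, upper unit (2R,3R,4R) | O[C@@H]1[C@@H]2c3c(OCc4ccccc4)cc(OCc4ccccc4)cc3O[C@@H]1c1cc(OCc4ccccc4)c(OCc4ccccc4)c(OCc4ccccc4)c1Oc1cc(cc(OCc4ccccc4)c1OCc4ccccc4)C(=O)O[C@@H]1Cc3c(OCc4ccccc4)cc(OCc4ccccc4)c2c3O[C@@H]1c1cc(OCc4ccccc4)c(OCc4ccccc4)c(OCc4ccccc4)c1 | intermediate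
25 | 3,4,5-tris(benzyloxy)benzoic acid | OC(=O)c1cc(OCc2ccccc2)c(OCc2ccccc2)c(OCc2ccccc2)c1 | starting material
26 | pentadeca-O-benzyl derivative of the target | O=C(O[C@@H]1[C@@H]2c3c(OCc4ccccc4)cc(OCc4ccccc4)cc3O[C@@H]1c1cc(OCc4ccccc4)c(OCc4ccccc4)c(OCc4ccccc4)c1Oc1cc(cc(OCc4ccccc4)c1OCc4ccccc4)C(=O)O[C@@H]1Cc3c(OCc4ccccc4)cc(OCc4ccccc4)c2c3O[C@@H]1c1cc(OCc4ccccc4)c(OCc4ccccc4)c(OCc4ccccc4)c1)c1cc(OCc4ccccc4)c(OCc4ccccc4)c(OCc4ccccc4)c1 | intermediate
27 | CNP0601265.1 | O=C(O[C@@H]1[C@@H]2c3c(O)cc(O)cc3O[C@@H]1c1cc(O)c(O)c(O)c1Oc1cc(cc(O)c1O)C(=O)O[C@@H]1Cc3c(O)cc(O)c2c3O[C@@H]1c1cc(O)c(O)c(O)c1)c1cc(O)c(O)c(O)c1 | target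

**Totals**

Total steps: 19. Longest linear sequence: 11 steps (4 → 27 through steps 3–7 and 14–19; the branches from 12 and from 14 are equally long).

**Steps most likely to fail**

1. Step 16 (Proposed new method). The donor-stabilised quinone methide may be too weak an electrophile for a cis-disubstituted alkenylboronate, so that intermolecular oligomerisation or re-addition of methanol wins. Ring closure at oxygen may be lost to transfer of the alkenyl group from boron to carbon. Leakage between exo and endo modes or between the two faces would give C3 or C4 epimers.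
Fallback, using known reaction types only: it sets out from 21 and comes back to the route at 24. The pinacol ester is exchanged with KHF2 (MeOH/H2O, rt) to give the potassium trifluoroborate F1. BF3·OEt2 (CH2Cl2/MeCN, −40 °C, high dilution) ionises the benzhydryl methyl ether, and the (Z)-alkenyl group moves from boron to C4 with retention of the double-bond geometry (Lewis acid-mediated alkenylation of a benzhydryl cation by an alkenyltrifluoroborate). This closes the macrocycle through the same C3–C4 bond and gives the macrocyclic (Z)-alkenyl phenol F2; C4 epimers would be separated here. A Jacobsen–Katsuki epoxidation of the cis-aryl alkene (the antipode of the (salen)MnCl complex, a trivalent manganese catalyst, that matches the required face; mCPBA, N-methylmorpholine N-oxide, CH2Cl2, −78 °C) gives the cis-epoxide F3. Catalytic camphorsulfonic acid then lets the ring A phenol open F3 in the 6-endo sense at the benzylic carbon with inversion, which should deliver the 2,3-cis alcohol 24.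

2. Step 10. Oxidative addition of monovalent copper to the doubly ortho-substituted bromide may be slow, with protodebromination and base-induced loss of the aldehyde competing.
Fallback: it sets out from 14 and 13 and comes back at 16. Aldehyde 14 is treated with [hydroxy(tosyloxy)iodo]mesitylene in CF3CH2OH/CH2Cl2, where the trivalent iodine enters ortho to the formyl group and gives the aryl(mesityl)iodonium tosylate F4. Metal-free O-arylation of phenol 13 with F4 (K2CO3 or t-BuOK, THF, rt) transfers the formyl-bearing aryl group and gives 16.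

3. Step 12. Rhodium hydride-mediated isomerisation may erode the Z geometry, or the ortho aryloxy group may stall the vinylidene pathway.
Fallback: it sets out from 16 and comes back at 18. A Stork–Zhao olefination of 16 (Ph3P+CH2I I−, NaHMDS, THF/DMPU, −78 °C) gives the (Z)-vinyl iodide F5. Miyaura borylation of F5 (B2pin2, PdCl2(dppf), KOPh, toluene, 50 °C) proceeds with retention and gives 18.

Further compounds
F1 | step 16 | potassium (Z)-alkenyltrifluoroborate corresponding to 21 | O=C(O[C@@H]1Cc2c(OCc3ccccc3)cc(OCc3ccccc3)c(C(OC)c3c(O)cc(OCc4ccccc4)cc3OCc3ccccc3)c2O[C@@H]1c1cc(OCc2ccccc2)c(OCc2ccccc2)c(OCc2ccccc2)c1)c1cc(Oc2c(/C=C\[B-](F)(F)F)cc(OCc3ccccc3)c(OCc3ccccc3)c2OCc2ccccc2)c(OCc2ccccc2)c(OCc2ccccc2)c1.[K+]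
F2 | step 16 | macrocyclic (Z)-alkene with the 2-hydroxy-4,6-bis(benzyloxy)phenyl group (ring A, free O1–H) on C4 and a cis C2=C3 double bond | Oc1cc(OCc5ccccc5)cc(OCc5ccccc5)c1[C@H]2/C=C\c3cc(OCc5ccccc5)c(OCc5ccccc5)c(OCc5ccccc5)c3Oc3cc(cc(OCc5ccccc5)c3OCc5ccccc5)C(=O)O[C@@H]3Cc4c(OCc5ccccc5)cc(OCc5ccccc5)c2c4O[C@@H]3c2cc(OCc5ccccc5)c(OCc5ccccc5)c(OCc5ccccc5)c2
F3 | step 16 | cis-2,3-epoxide of F2 | Oc1cc(OCc5ccccc5)cc(OCc5ccccc5)c1[C@H]2[C@H]6O[C@H]6c3cc(OCc5ccccc5)c(OCc5ccccc5)c(OCc5ccccc5)c3Oc3cc(cc(OCc5ccccc5)c3OCc5ccccc5)C(=O)O[C@@H]3Cc4c(OCc5ccccc5)cc(OCc5ccccc5)c2c4O[C@@H]3c2cc(OCc5ccccc5)c(OCc5ccccc5)c(OCc5ccccc5)c2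
F4 | step 10 | [2,3,4-tris(benzyloxy)-6-formylphenyl](2,4,6-trimethylphenyl)iodonium 4-methylbenzenesulfonate | O=Cc1cc(OCc2ccccc2)c(OCc2ccccc2)c(OCc2ccccc2)c1[I+]c1c(C)cc(C)cc1C.Cc1ccc(cc1)S(=O)(=O)[O-]
F5 | step 12 | methyl 3,4-bis(benzyloxy)-5-{2,3,4-tris(benzyloxy)-6-[(Z)-2-iodoethenyl]phenoxy}benzoate | COC(=O)c1cc(Oc2c(/C=C\I)cc(OCc3ccccc3)c(OCc3ccccc3)c2OCc2ccccc2)c(OCc2ccccc2)c(OCc2ccccc2)c1
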